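## Retrosynthetic overview

- Meridianin F is traced back to its 2‑methylthio analogue. The pyrimidine C2–NH2 is installed last by S‑oxidation and displacement with ammonia.
- The indole is disconnected at C2–C3. C3 is bonded to C3a of the dibromobenzo ring and to C4 of the pyrimidine ring, so before closure it is a CH2 acidified by both rings (charge on the pyrimidine nitrogens). C2 is the carbon of an isocyanide on the future indole nitrogen, already at the right oxidation level.
- The isocyanide comes from the formamide, the aniline and the nitro diarylmethane. The diarylmethane is made by SNAr of tert‑butyl (2‑methylthiopyrimidin‑4‑yl)acetate on 1,2‑dibromo‑4‑fluoro‑5‑nitrobenzene, then decarboxylation. The ester is a temporary activating group, chosen because an unstabilized methylpyrimidine anion is likely to undergo electron transfer with the nitroarene.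
- Ring order: the benzene and pyrimidine rings are bought; the pyrrole ring is the only ring formed.

Key step: step 8

## Route

Step 1
Reactants: 1 1,2‑dibromo‑4‑fluorobenzene
Product: 2 1,2‑dibromo‑4‑fluoro‑5‑nitrobenzene
Conditions: fuming HNO3, conc. H2SO4, 0 °C → rt
Reagents that add atoms: nitric acid, O[N+](=O)[O-]
Why: Electrophilic aromatic nitration; fluorine directs ortho (its para position carries Br), and C5 is also para to the C2 bromine and less hindered than C3 between F and Br, so the nitro group should enter at C5.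

Step 2
Reactants: 3 4‑methyl‑2‑(methylthio)pyrimidine
Product: 4 tert‑butyl 2‑[2‑(methylthio)pyrimidin‑4‑yl]acetate
Conditions: LiN(SiMe3)2 (2.1 equiv), THF, −78 °C; then Boc2O (1.0 equiv), −78 → 0 °C; aq NH4Cl
Reagents that add atoms: di‑tert‑butyl dicarbonate, CC(C)(C)OC(=O)OC(=O)OC(C)(C)C
Why: Lateral deprotonation of the 4‑methyl group to an aza‑enolate and C‑acylation by Boc2O (Claisen‑type carboxylation of a methylazine); the second equivalent of base is taken up by the more acidic product, which should stop double acylation.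

Step 3
Reactants: 2 1,2‑dibromo‑4‑fluoro‑5‑nitrobenzene; 4 tert‑butyl 2‑[2‑(methylthio)pyrimidin‑4‑yl]acetate
Product: 5 tert‑butyl 2‑(4,5‑dibromo‑2‑nitrophenyl)‑2‑[2‑(methylthio)pyrimidin‑4‑yl]acetate (racemic)
Conditions: Cs2CO3 (2.5 equiv), DMF, argon, rt → 50 °C
Reagents that add atoms: none
Why: SNAr through a Meisenheimer adduct: the ester‑ and pyrimidine‑stabilized carbanion of 4 displaces the fluoride ortho to the nitro group, which should leave far faster than the bromide para to it; the new CH center is racemic and is erased in step 4.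

Step 4
Reactants: 5 tert‑butyl 2‑(4,5‑dibromo‑2‑nitrophenyl)‑2‑[2‑(methylthio)pyrimidin‑4‑yl]acetate
Product: 7 4‑[(4,5‑dibromo‑2‑nitrophenyl)methyl]‑2‑(methylthio)pyrimidine, via carboxylic acid 6 (not isolated)
Conditions: TFA, CH2Cl2, rt; concentrate; toluene, 80 °C
Reagents that add atoms: none
Why: Acidolysis of the tert‑butyl ester (loss of isobutene) gives an α‑(2‑nitroaryl)‑α‑(pyrimidin‑4‑yl)acetic acid, which should decarboxylate readily through its enamine‑type tautomer, as azin‑4‑ylacetic acids do.

Step 5
Reactants: 7 4‑[(4,5‑dibromo‑2‑nitrophenyl)methyl]‑2‑(methylthio)pyrimidine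
Product: 8 4,5‑dibromo‑2‑{[2‑(methylthio)pyrimidin‑4‑yl]methyl}aniline
Conditions: Fe powder, AcOH, EtOH, 60 °C
Reagents that add atoms: none
Why: Béchamp‑type reduction of the nitro group by iron in acetic acid, which should leave the aryl bromides, the thioether and the pyrimidine untouched.

Step 6
Reactants: 8 4,5‑dibromo‑2‑{[2‑(methylthio)pyrimidin‑4‑yl]methyl}aniline
Product: 9 N‑(4,5‑dibromo‑2‑{[2‑(methylthio)pyrimidin‑4‑yl]methyl}phenyl)formamide
Conditions: HCO2H/Ac2O (premixed at 55 °C, then cooled), THF, 0 °C → rt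
Reagents that add atoms: acetic formic anhydride, CC(=O)OC=O, made from formic acid, OC=O, and acetic anhydride, CC(=O)OC(C)=O
Why: N‑Formylation of a weakly nucleophilic aniline by the mixed anhydride, which transfers the formyl group because the formyl carbonyl is the more electrophilic and less hindered one.

Step 7
Reactants: 9 N‑(4,5‑dibromo‑2‑{[2‑(methylthio)pyrimidin‑4‑yl]methyl}phenyl)formamide
Product: 10 4‑[(4,5‑dibromo‑2‑isocyanophenyl)methyl]‑2‑(methylthio)pyrimidine
Conditions: POCl3, Et3N, CH2Cl2, −30 → 0 °C; cold aq Na2CO3 work‑up, used at once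
Reagents that add atoms: none
Why: Dehydration of an N‑aryl formamide to the isocyanide (Ugi method) by O‑phosphorylation and amine‑induced elimination; triethylamine should be too weak to deprotonate the diarylmethane CH2 appreciably at this temperature, so 10 should be isolable.

Step 8
Reactants: 10 4‑[(4,5‑dibromo‑2‑isocyanophenyl)methyl]‑2‑(methylthio)pyrimidine
Product: 14 5,6‑dibromo‑3‑[2‑(methylthio)pyrimidin‑4‑yl]‑1H‑indole, via lithium aza‑enolate 11 (not isolated), via 2‑lithio‑3H‑indole 12 (not isolated), via lithium indolide 13 (not isolated)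
Conditions: LiN(SiMe3)2 (1.2 equiv), THF, −78 °C → rt; then sat. aq NH4Cl
Reagents that add atoms: none
Why: The silylamide removes a proton from the CH2 of 10, which is acidified by the dibromoaryl ring and by the pyrimidin‑4‑yl group (aza‑enolate 11, charge on the ring nitrogens), and the carbanion carbon adds to the terminal divalent carbon of the ortho isocyanide to form the C2–C3 bond and the imidoyl anion 12. The closest known reaction is the Ito–Saegusa indole synthesis, the cyclization of ortho‑isocyanobenzyl carbanions, here with a pyrimidin‑4‑yl group as the anion‑stabilizing substituent. The pyrrole ring closes in a 5‑endo‑dig mode, the isocyanide N≡C bond lying inside the new five‑membered ring. The C3–H of 12, flanked by the imine, the arene and the pyrimidine, then shifts to give the aromatic indolide 13, so the only stereocenter formed (C3 of 12) is transient and the product has none. The step needs carbon attack on the isocyanide to win over isocyanide oligomerization and over any reaction of base at the two C–Br bonds; the intramolecular five‑membered closure and the acidity of the CH2, which allows a hindered non‑nucleophilic amide base at low temperature instead of an alkyllithium, should secure this.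

Step 9
Reactants: 14 5,6‑dibromo‑3‑[2‑(methylthio)pyrimidin‑4‑yl]‑1H‑indole
Product: 16 5,6‑dibromo‑3‑[2‑(methylsulfonyl)pyrimidin‑4‑yl]‑1H‑indole, via sulfoxide 15 (not isolated)
Conditions: mCPBA (2.2 equiv), CH2Cl2/THF, 0 °C → rt; aq Na2S2O3/NaHCO3
Reagents that add atoms: 3‑chloroperoxybenzoic acid, OOC(=O)c1cccc(Cl)c1
Why: Chemoselective S‑oxidation of the thioether by the peracid through the sulfoxide to the sulfone; the indole C2=C3 bond is deactivated by conjugation with the pyrimidine and by the two bromines and should not be oxidized at this temperature.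

Step 10
Reactants: 16 5,6‑dibromo‑3‑[2‑(methylsulfonyl)pyrimidin‑4‑yl]‑1H‑indole
Product: 17 Meridianin F, 4‑(5,6‑dibromo‑1H‑indol‑3‑yl)pyrimidin‑2‑amine
Conditions: NH3 (0.5 M in 1,4‑dioxane, excess), sealed tube, 90 °C
Reagents that add atoms: ammonia, N
Why: SNAr (addition–elimination) at C2 of the pyrimidine with methanesulfinate as leaving group, activated by both ring nitrogens; a non‑nucleophilic solvent avoids alkoxy exchange and the aryl bromides are inert to ammonia without a metal catalyst.

## Compound list

1 | 1,2‑dibromo‑4‑fluorobenzene | Fc1ccc(Br)c(Br)c1 | starting material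
2 | 1,2‑dibromo‑4‑fluoro‑5‑nitrobenzene | O=[N+]([O-])c1cc(Br)c(Br)cc1F | intermediate
3 | 4‑methyl‑2‑(methylthio)pyrimidine | CSc1nccc(C)n1 | starting material
4 | tert‑butyl 2‑[2‑(methylthio)pyrimidin‑4‑yl]acetate | CSc1nccc(CC(=O)OC(C)(C)C)n1 | intermediate
5 | tert‑butyl 2‑(4,5‑dibromo‑2‑nitrophenyl)‑2‑[2‑(methylthio)pyrimidin‑4‑yl]acetate, racemic | CSc1nccc(C(C(=O)OC(C)(C)C)c2cc(Br)c(Br)cc2[N+](=O)[O-])n1 | intermediate
6 | 2‑(4,5‑dibromo‑2‑nitrophenyl)‑2‑[2‑(methylthio)pyrimidin‑4‑yl]acetic acid, racemic, not isolated | CSc1nccc(C(C(=O)O)c2cc(Br)c(Br)cc2[N+](=O)[O-])n1 | intermediate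
7 | 4‑[(4,5‑dibromo‑2‑nitrophenyl)methyl]‑2‑(methylthio)pyrimidine | CSc1nccc(Cc2cc(Br)c(Br)cc2[N+](=O)[O-])n1 | intermediate
8 | 4,5‑dibromo‑2‑{[2‑(methylthio)pyrimidin‑4‑yl]methyl}aniline | CSc1nccc(Cc2cc(Br)c(Br)cc2N)n1 | intermediate
9 | N‑(4,5‑dibromo‑2‑{[2‑(methylthio)pyrimidin‑4‑yl]methyl}phenyl)formamide | CSc1nccc(Cc2cc(Br)c(Br)cc2NC=O)n1 | intermediate
10 | 4‑[(4,5‑dibromo‑2‑isocyanophenyl)methyl]‑2‑(methylthio)pyrimidine | CSc1nccc(Cc2cc(Br)c(Br)cc2[N+]#[C-])n1 | intermediate
11 | lithium aza‑enolate (benzylic carbanion) of 10, not isolated | [Li+].CSc1nccc([CH-]c2cc(Br)c(Br)cc2[N+]#[C-])n1 | intermediate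
12 | 5,6‑dibromo‑2‑lithio‑3‑[2‑(methylthio)pyrimidin‑4‑yl]‑3H‑indole, racemic at C3, not isolated | [Li]C1=Nc2cc(Br)c(Br)cc2C1c1ccnc(SC)n1 | intermediate
13 | lithium 5,6‑dibromo‑3‑[2‑(methylthio)pyrimidin‑4‑yl]indol‑1‑ide, not isolated | [Li+].CSc1nccc(-c2c[n-]c3cc(Br)c(Br)cc23)n1 | intermediate
14 | 5,6‑dibromo‑3‑[2‑(methylthio)pyrimidin‑4‑yl]‑1H‑indole | CSc1nccc(-c2c[nH]c3cc(Br)c(Br)cc23)n1 | intermediate
15 | 5,6‑dibromo‑3‑[2‑(methylsulfinyl)pyrimidin‑4‑yl]‑1H‑indole, racemic at sulfur, not isolated | CS(=O)c1nccc(-c2c[nH]c3cc(Br)c(Br)cc23)n1 | intermediate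
16 | 5,6‑dibromo‑3‑[2‑(methylsulfonyl)pyrimidin‑4‑yl]‑1H‑indole | CS(=O)(=O)c1nccc(-c2c[nH]c3cc(Br)c(Br)cc23)n1 | intermediate
17 | Meridianin F, 4‑(5,6‑dibromo‑1H‑indol‑3‑yl)pyrimidin‑2‑amine (no stereocenters) | Nc1nccc(-c2c[nH]c3cc(Br)c(Br)cc23)n1 | target

## Step count

Total: 10 steps. Longest linear sequence: 9 steps (steps 1 and 3–10, from 1); step 2 is a one‑step branch from 3.

## Steps most likely to fail, with fallbacks

**Step 8 (key cyclization).** The aza‑enolate is strongly delocalized onto the pyrimidine nitrogens and may be too weak a carbon nucleophile toward the isocyanide carbon at low temperature. On warming, isocyanide oligomerization could then compete with the five‑membered closure. The fallback sets out from nitro compound 7 and comes back at indole 14. Condensation of the activated CH2 of 7 with N,N‑dimethylformamide dimethyl acetal (DMF, 100 °C) should give the enamine 2‑(4,5‑dibromo‑2‑nitrophenyl)‑N,N‑dimethyl‑2‑[2‑(methylthio)pyrimidin‑4‑yl]ethenamine F1 as an E/Z mixture. Reduction with Fe powder in AcOH at 80 °C should then give the aniline, which adds to the enamine carbon and loses dimethylamine to give 14. This is the Leimgruber–Batcho indole synthesis in its variant for 3‑substituted indoles.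

**Step 7 (isocyanide formation).** The phosphorylated formamide or the isocyanide itself may be lost by hydrolysis back to 9 on work‑up, by oligomerization on concentration, or by uncontrolled early cyclization. The fallback sets out from aniline 8 and comes back at isocyanide 10. It is the Hofmann carbylamine reaction under phase transfer (CHCl3, 50% aq NaOH, BnEt3NCl, CH2Cl2, rt): dichlorocarbene adds to the amine nitrogen and two eliminations of HCl give 10 without any acidic activating agent. Any 10 that cyclizes under these basic conditions gives 14, which is also on the route. This fallback makes no new compound (F0).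

**Step 9 (S‑oxidation).** The unprotected indole C2=C3 bond may be oxidized in competition with sulfur, or poor solubility may leave the oxidation incomplete. The fallback sets out from 14 and comes back at target 17, with the indole nitrogen masked during the oxidation. Boc2O and catalytic DMAP in MeCN should give tert‑butyl 5,6‑dibromo‑3‑[2‑(methylthio)pyrimidin‑4‑yl]‑1H‑indole‑1‑carboxylate F2. mCPBA in CH2Cl2 should give tert‑butyl 5,6‑dibromo‑3‑[2‑(methylsulfonyl)pyrimidin‑4‑yl]‑1H‑indole‑1‑carboxylate F3. NH3 in dioxane at rt to 40 °C should give tert‑butyl 3‑(2‑aminopyrimidin‑4‑yl)‑5,6‑dibromo‑1H‑indole‑1‑carboxylate F4, and TFA in CH2Cl2 should remove the carbamate to give 17.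

## Further compounds

F1 | step 8 | 2‑(4,5‑dibromo‑2‑nitrophenyl)‑N,N‑dimethyl‑2‑[2‑(methylthio)pyrimidin‑4‑yl]ethenamine, E/Z mixture | CN(C)C=C(c1ccnc(SC)n1)c1cc(Br)c(Br)cc1[N+](=O)[O-]
F0 | step 7 | none | none
F2 | step 9 | tert‑butyl 5,6‑dibromo‑3‑[2‑(methylthio)pyrimidin‑4‑yl]‑1H‑indole‑1‑carboxylate | CSc1nccc(-c2cn(C(=O)OC(C)(C)C)c3cc(Br)c(Br)cc23)n1
F3 | step 9 | tert‑butyl 5,6‑dibromo‑3‑[2‑(methylsulfonyl)pyrimidin‑4‑yl]‑1H‑indole‑1‑carboxylate | CS(=O)(=O)c1nccc(-c2cn(C(=O)OC(C)(C)C)c3cc(Br)c(Br)cc23)n1
F4 | step 9 | tert‑butyl 3‑(2‑aminopyrimidin‑4‑yl)‑5,6‑dibromo‑1H‑indole‑1‑carboxylate | Nc1nccc(-c2cn(C(=O)OC(C)(C)C)c3cc(Br)c(Br)cc23)n1
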